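**The runs.** Start from the theta run, charged with less coupling partner than starting material, which makes the partner its limiting reagent.

| flask | starting material | coupling partner | temperature | remark | time |
|---|---|---|---|---|---|
| theta | 0.092 M | 0.074 M | 15 °C | run made earlier |  |
| epsilon | 0.092 M | 0.17 M | 37 °C | run made earlier |  |
| Monday's | 0.092 M | 0.110 M | 25 °C |  | 20 min |
| Sunday's | 0.092 M | 0.110 M | 45 °C |  | 20 min |
| Saturday's | 0.092 M | 0.110 M | 5 °C |  | 20 min |

| run | time / min | bis adduct / % | starting material / % |
|---|---|---|---|
| theta | 2.50 | 6.3 | 50.4 |
| theta | 8.00 | 7.0 | 35.3 |
| theta | 12.0 | 7.0 | 32.3 |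
| theta | 20.0 | 6.6 | 31.7 |
| theta | 30.0 | 6.8 | 31.6 |
| theta | 40.0 | 6.6 | 31.4 |
| epsilon | 1.00 | 8.8 | 4.1 |
| epsilon | 1.50 | 5.9 | 1.4 |
| epsilon | 3.00 | 2.3 | 0.1 |
| epsilon | 4.00 | 1.1 | 0 |
| epsilon | 8.00 | 0 | 0.3 |
| epsilon | 15.0 | 0.1 | 0 |

(readings scatter by 0.3 percentage points)

- the numbers in the tables scatter with a standard deviation of 0.3 percentage points
- a reading or a percentage of bis adduct counts all its forms, free or not

- the flask that comes out highest in amount of bis adduct, in percent of the starting material charged, or "all alike" when all lie within 1.5 percentage points (Monday's / Sunday's / Saturday's / all alike)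
- bis adduct at the end, in percent of the starting material charged, Monday's
- bis adduct at the end, in percent of the starting material charged, Sunday's
- bis adduct at the end, in percent of the starting material charged, Saturday's

**The ledger.** Keep the books in percent of the starting material charged. Theta's coupling partner then comes to 80.4%. Starting material and bis adduct stand still from 20.0 min on, so take that whole charge as used. Enter first one partner for each starting material consumed, which is 68.6%. That leaves 12 percentage points to explain. Enter next the second partner inside the standing bis adduct, 6.6%. The epsilon run, charged with more partner than starting material, loses bis adduct from 8.8% to 1.1%, so book the remaining 5.4 points against that loss. The books close. Call the total the partner bill, the partner spent per starting material consumed: 1.17.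

**The reckoning.** Theta's bill above one has two entries: the second partner, paid at the fork where a once-coupled molecule takes it, and the partner booked against the loss of bis adduct, paid after that fork. Bis adduct per starting material consumed reads 12.7% at theta's first reading and 9.18% at epsilon's, lower despite more partner. Read this as a tentative sign that warmth tilts the fork away. The new flasks hold 1.20 equivalents, which at theta's bill pays for 103% of the starting material. Theta kept 9.62% of what it consumed as bis adduct. So commit to Saturday's, the coldest flask, as highest and above that figure, and to Sunday's as lowest and below it.

**The result.** The forecast, which differs from this reckoning, names Sunday's, with 4.5% for Monday's, 5.8% for Sunday's and 3.7% for Saturday's, on the ground that “the warmest flask keeps slightly more”. The flasks give Saturday's as highest, with 4.87% for Monday's, 0.0933% for Sunday's and 19.2% for Saturday's.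

    single product → side product (k = 0.00220 s⁻¹, Ea = 85.0 kJ mol⁻¹)
    coupling partner + bis adduct → triple product + by-product (k = 0.0290 L mol⁻¹ s⁻¹, Ea = 47.0 kJ mol⁻¹)
    coupling partner + single product → bis adduct + by-product (k = 0.0700 L mol⁻¹ s⁻¹, Ea = 40.0 kJ mol⁻¹)
    crystals ⇌ bis adduct, rate k4*(cs4 - [bis adduct]) while solid is left; crystals form when [bis adduct] > cs4 (solubility = 5.20 mM, k = 0.120 s⁻¹)
    single product → decomposed reagent (k = 0.00470 s⁻¹, Ea = 77.0 kJ mol⁻¹)
    starting material + coupling partner → single product + by-product (k = 0.0490 L mol⁻¹ s⁻¹, Ea = 57.0 kJ mol⁻¹)
    (constants at 5 °C)

**The crossing.** Saturday's bill, read by the same rule at 20.0 min, is 1.36, above theta's. In Saturday's flask at 2.12 min, decomposition of single product and its second coupling stand near level, at a ratio of 1.1. Take that decomposition out of Saturday's flask and bis adduct goes from 19.2% to 30.5%, which is a part of the reason and not the whole.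

**Second flask.** Saturday's recipe read at 5.0 min has 40.0% starting material left. Saturday's bill then leaves 31.8% of the partner's own charge, and theta's bill leaves 41.1%. The computed flask holds 32.2%.

The readings are calculated with constants of no real substance; the scatter is artificial.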